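The reading at 8.0 h comes late in the noon flask, so I watched two things: how much X had been spent by then, and how the spent X was shared out.

the same everywhere: X 0.40 M
- noon: E 0.72 M; the very flask that is asked about, followed so far
- summer: E 1.1 M; run made earlier
- flask: E 0.720 M; time 8.0 h

| run | time / h | X / % | G / % | D / % | J / % | L / % |
|---|---|---|---|---|---|---|
| noon | 0.133 | 91.8 | 0 | 0.7 | 3.5 | 0 |
| noon | 0.333 | 85.8 | 0.3 | 2.1 | 11.0 | 1.2 |
| noon | 0.667 | 71.0 | 0 | 7.3 | 18.3 | 0.6 |
| noon | 1.00 | 61.9 | 1.2 | 9.2 | 26.8 | 0 |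
| noon | 1.33 | 54.5 | 2.4 | 10.9 | 33.4 | 0 |
| noon | 2.00 | 40.1 | 3.8 | 11.7 | 43.6 | 0 |
| noon | 2.50 | 30.5 | 6.0 | 12.8 | 51.6 | 0.1 |
| summer | 0.833 | 67.8 | 0.5 | 7.3 | 23.4 | 0 |
| summer | 1.50 | 48.6 | 2.8 | 11.3 | 35.5 | 0.4 |
| summer | 2.50 | 30.7 | 6.5 | 13.2 | 50.5 | 0 |
| summer | 3.00 | 26.0 | 9.1 | 11.1 | 53.7 | 3.6 |
| summer | 4.00 | 17.3 | 12.0 | 10.8 | 59.3 | 5.3 |
| summer | 5.00 | 9.5 | 12.9 | 8.9 | 61.9 | 3.3 |
| summer | 6.00 | 5.3 | 16.0 | 9.1 | 64.7 | 4.2 |

(each reading ± 1 percentage point)

1. the largest share of what was charged as X, at 8.0 h belongs to (L / J / D / G / X)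
2. the largest share itself, whichever of these holds it, in percent of the X charged

- the numbers in the tables scatter by 1 percentage point (one standard deviation)
- a reading or a percentage of J counts all its forms, free or not

Noon and summer look nearly the same, and at 2.50 h they were: X stood at 30.5% in noon and 30.7% in summer, and J at 51.6% and 50.5%. Yet summer had cE 1.1 M and noon 0.72 M. Those gaps lie near the scatter, so I read no effect of E and expected noon to follow summer's course.

I then wrote the balance of X, the smaller charge. Summer's last reading, at 6.00 h, adds up to 99.3%, so the five columns hold the X. That reading puts 72.8% of the spent X in J plus L, and noon's last puts 74.4% there. I call this fraction, J plus L over X spent, the J share; the usual term is selectivity.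

Read as first-order decay, summer's last X gives a decay constant of 0.490 h⁻¹, so I expected 1.99% of the X left in noon at 8.0 h and J plus L at 71.3%. Taking off summer's last L of 4.2% left J near 67.1%, which is more than D and G together, at 26.7%.

The forecast named J at 68%, a little above my figure for J, holding that “This split holds throughout both runs”.

At 8.0 h the noon flask gave J at 64.6% and L at 8.05%, so J plus L came to 72.7% against my 71.3%, and L stood higher than in summer's last reading.

    X → D (k = 0.119 h⁻¹)
    D → G (k = 0.273 h⁻¹)
    X → J (k = 0.347 h⁻¹)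
    Z ⇌ J, rate k4*(cs4 - [J]) while solid is left; crystals form when [J] > cs4 (solubility = 0.260 M, k = 3.66 h⁻¹)
    J → L (k = 0.0195 h⁻¹)

The neighbour flask has noon's charge and is read at 2.0 h. The same constant leaves 37.6% of its X, and the J share then gives J plus L of 45.4%. That flask held X at 39.4%, J at 44.1% and L at 1.00%, so its J plus L stood at 45.1%.

The earlier runs and the new flask stem from a simulated flask for an exercise, noise included.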